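**Retrosynthetic overview**
- Target ⇒ 6-oxo-7-ene-15,17-diacid: the C8–H stereocentre and the C6=C7 alkene come from a C6 tosylhydrazone (C=N bond formation), then hydride addition and allylic-diazene retro-ene 1,3-transposition.
- ⇒ ent-16-acetoxylabda-7,13E-dien-15-oic acid: the C6 ketone and the C17 acid are installed by C–H oxygenation (CrO3, then SeO2, then chlorite).
- ⇒ acyclic (2E,6E,10E)-tetraenoic acid: rings A and B close in one catalytic asymmetric proton-initiated cascade, ring A first, then ring B (new step); no ring is formed afterwards.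
- ⇒ farnesyl bromide + tert-butyl acetoacetate dianion, (E)-enol triflate, Negishi coupling with acetoxymethylzinc bromide (fixes the 13E alkene), ester cleavage.

Assumption: the (R,R) antipode of the IDPi acid is taken to give the ent series; the sense of induction follows the catalyst antipode, so the mirror-image catalyst is used if a scouting run shows the opposite sense.
Labdane numbering (C1–C20) is used for the bicyclic compounds. The IDPi acid is used at 5 mol % and its preparation is not counted.

**Step 1**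
Reactants: 1 (2E,6E)-farnesyl bromide; 2 tert-butyl acetoacetate
Product: 4 tert-butyl (6E,10E)-7,11,15-trimethyl-3-oxohexadeca-6,10,14-trienoate, via acetoacetate dianion 3 (not isolated)
Conditions: 2, NaH, THF, 0 °C; n-BuLi, 0 °C; then 1, 0 °C to rt; cold 1 M HCl quench
Reagents that add atoms: none
Why: Weiler acetoacetate dianion alkylation, in which the more basic terminal carbanion displaces the primary allylic bromide by SN2 without touching the E alkenes; no stereocentre is formed.

**Step 2**
Reactants: 4 tert-butyl (6E,10E)-7,11,15-trimethyl-3-oxohexadeca-6,10,14-trienoate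
Product: 5 tert-butyl (2E,6E,10E)-7,11,15-trimethyl-3-[(trifluoromethylsulfonyl)oxy]hexadeca-2,6,10,14-tetraenoate
Conditions: Tf2O, 25% aq. Me4NOH, hexane, 5 °C
Reagents that add atoms: trifluoromethanesulfonic anhydride, O=S(=O)(OS(=O)(=O)C(F)(F)F)C(F)(F)F
Why: Stereoselective enol triflation of a β-keto ester, in which the non-chelating tetramethylammonium counter-ion gives the extended enolate and hence the (E)-enol triflate (OTf anti to the ester), which fixes the later C13=C14 geometry.

**Step 3**
Reactants: 5 tert-butyl (2E,6E,10E)-7,11,15-trimethyl-3-[(trifluoromethylsulfonyl)oxy]hexadeca-2,6,10,14-tetraenoate; 6 bromomethyl acetate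
Product: 8 tert-butyl (2E,6E,10E)-3-(acetoxymethyl)-7,11,15-trimethylhexadeca-2,6,10,14-tetraenoate, via (acetoxymethyl)zinc bromide 7 (not isolated)
Conditions: 6, Zn dust, LiCl, THF, 25 °C; then 5, Pd(OAc)2 (2 mol %), SPhos (4 mol %), THF, 25 °C
Reagents that add atoms: none
Why: Negishi cross-coupling, in which oxidative addition into the vinyl triflate and transmetalation from the acyloxymethylzinc halide (no β-hydrogen) go with retention, so the acetoxymethyl group ends up trans to the ester (13E).

**Step 4**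
Reactants: 8 tert-butyl (2E,6E,10E)-3-(acetoxymethyl)-7,11,15-trimethylhexadeca-2,6,10,14-tetraenoate
Product: 10 (2E,6E,10E)-3-(acetoxymethyl)-7,11,15-trimethylhexadeca-2,6,10,14-tetraenoic acid, via trimethylsilyl ester 9 (not isolated)
Conditions: TMSOTf, 2,6-lutidine, CH2Cl2, 0 °C; then pH 4 aqueous citrate
Reagents that add atoms: none
Why: Silyl triflate-mediated tert-butyl ester cleavage (carbonyl silylation, loss of isobutene) under lutidine buffering, which leaves the acetate and the acid-sensitive polyene untouched; no stereocentre is involved.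

**Step 5**
Reactants: 10 (2E,6E,10E)-3-(acetoxymethyl)-7,11,15-trimethylhexadeca-2,6,10,14-tetraenoic acid
Product: 12 (5R,9R,10R)-16-acetoxy-ent-labda-7,13E-dien-15-oic acid, via labd-13-en-8-yl cation 11 (not isolated)
Conditions: (R,R)-IDPi acid [(R)-3,3′-Ar2-BINOL-O2P(=NSO2C6F5)]2NH, Ar = 9,9-dimethylfluoren-2-yl (5 mol %), (CF3)3COH, −30 °C, 72 h
Reagents that add atoms: none
Why: Proposed new method: a confined chiral imidodiphosphorimidate Brønsted acid in a fluorinated alcohol protonates the terminal 14,15-alkene of the chair–chair folded all-E polyene while the distal CO2H hydrogen-bonds to the catalyst anion, C4–C5 and C9–C10 form in an antiperiplanar cascade (H-5 trans to C-20, C-9 chain equatorial, absolute sense from the catalyst antipode), the 13,14-alkene deactivated by CO2H and CH2OAc stays out, and the catalyst anion removes the axial H-7 of the C8 cation to give the 7,8-alkene; the closest known reaction types are the IDPi-catalysed asymmetric cyclization of homofarnesol to ambrox (ended by O–H capture, not proton loss) and the racemic superacid bicyclization of farnesyl- and geranylgeranyl-type acids to 7-ene bicycles.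

**Step 6**
Reactants: 12 (5R,9R,10R)-16-acetoxy-ent-labda-7,13E-dien-15-oic acid
Product: 13 (5R,9R,10S)-16-acetoxy-6-oxo-ent-labda-7,13E-dien-15-oic acid
Conditions: CrO3, 3,5-dimethylpyrazole, CH2Cl2, −20 °C
Reagents that add atoms: chromium trioxide, O=[Cr](=O)=O
Why: Chromium trioxide–3,5-dimethylpyrazole allylic oxidation, which attacks the electron-rich trisubstituted C7=C8 alkene at its only allylic methylene (C6) to give the 7-en-6-one while the 13,14-alkene is deactivated by CO2H and CH2OAc; no stereocentre changes.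

**Step 7**
Reactants: 13 (5R,9R,10S)-16-acetoxy-6-oxo-ent-labda-7,13E-dien-15-oic acid
Product: 14 (5R,9S,10S)-16-acetoxy-6,17-dioxo-ent-labda-7,13E-dien-15-oic acid
Conditions: SeO2, 1,4-dioxane, trace H2O, 95 °C
Reagents that add atoms: selenium dioxide, O=[Se]=O
Why: Vinylogous Riley oxidation, in which selenium dioxide reacts through the extended dienol of the enone at its γ-methyl group (C17) to give the enal; acids and esters do not enolize, so the side chain is untouched.

**Step 8**
Reactants: 14 (5R,9S,10S)-16-acetoxy-6,17-dioxo-ent-labda-7,13E-dien-15-oic acid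
Product: 15 (5R,9S,10S)-16-acetoxy-6-oxo-ent-labda-7,13E-diene-15,17-dioic acid
Conditions: NaClO2, NaH2PO4, 2-methyl-2-butene, t-BuOH/H2O, 0 °C to rt
Reagents that add atoms: sodium chlorite, [Na+].[O-]Cl=O
Why: Pinnick oxidation of the aldehyde by chlorous acid with 2-methyl-2-butene as hypochlorite scavenger; the ketone, alkenes and acetate are inert.

**Step 9**
Reactants: 15 (5R,9S,10S)-16-acetoxy-6-oxo-ent-labda-7,13E-diene-15,17-dioic acid
Product: 16 (5R,9S,10S)-16-acetoxy-6-(tosylhydrazono)-ent-labda-7,13E-diene-15,17-dioic acid (6E)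
Conditions: TsNHNH2, PPTS (10 mol %), 4 Å MS, THF, 60 °C
Reagents that add atoms: 4-methylbenzenesulfonohydrazide, Cc1ccc(cc1)S(=O)(=O)NN
Why: Acid-catalysed hydrazone condensation at the only ketone (C6), with the N–NHTs group on the C7 side away from C5 and the C4 methyls; the 17-acid is trans to C6 across C7=C8 and cannot cyclize onto it.

**Step 10**
Reactants: 16 (5R,9S,10S)-16-acetoxy-6-(tosylhydrazono)-ent-labda-7,13E-diene-15,17-dioic acid
Product: 19 (5R,8S,9R,10S)-16-acetoxy-ent-labda-6,13E-diene-15,17-dioic acid (CNP0108723.1), via tosylhydrazine 17 (not isolated), via allylic diazene 18 (not isolated)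
Conditions: catecholborane (6 equiv), CHCl3, 0 °C; then NaOAc·3H2O, 60 °C; 1 M HCl work-up
Reagents that add atoms: none
Why: Kabalka reductive 1,3-transposition, in which catecholborane delivers hydride to C6 from the face opposite the C20 and C19 methyls, acetate-induced loss of sulfinate gives the allylic diazene on the methyl-bearing face, and its retro-ene loss of N2 transfers hydrogen suprafacially to that face of C8 while the alkene moves to C6=C7, setting 8S (CO2H trans to the C9 chain) with no enolate at C8.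

**Compound list**
1 | (2E,6E)-farnesyl bromide | CC(C)=CCC/C(C)=C/CC/C(C)=C/CBr | starting material
2 | tert-butyl acetoacetate | CC(=O)CC(=O)OC(C)(C)C | starting material
3 | sodium lithium dianion of tert-butyl acetoacetate (not isolated) | [Na+].[Li+].[CH2-]C(=O)[CH-]C(=O)OC(C)(C)C | intermediate
4 | tert-butyl (6E,10E)-7,11,15-trimethyl-3-oxohexadeca-6,10,14-trienoate | CC(C)=CCC/C(C)=C/CC/C(C)=C/CCC(=O)CC(=O)OC(C)(C)C | intermediate
5 | tert-butyl (2E,6E,10E)-7,11,15-trimethyl-3-[(trifluoromethylsulfonyl)oxy]hexadeca-2,6,10,14-tetraenoate (OTf trans to the ester) | CC(C)=CCC/C(C)=C/CC/C(C)=C/CC/C(OS(=O)(=O)C(F)(F)F)=C\C(=O)OC(C)(C)C | intermediate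
6 | bromomethyl acetate | CC(=O)OCBr | starting material
7 | (acetoxymethyl)zinc bromide (not isolated) | CC(=O)OC[Zn]Br | intermediate
8 | tert-butyl (2E,6E,10E)-3-(acetoxymethyl)-7,11,15-trimethylhexadeca-2,6,10,14-tetraenoate (CH2OAc trans to the ester) | CC(C)=CCC/C(C)=C/CC/C(C)=C/CC/C(COC(C)=O)=C\C(=O)OC(C)(C)C | intermediate
9 | trimethylsilyl (2E,6E,10E)-3-(acetoxymethyl)-7,11,15-trimethylhexadeca-2,6,10,14-tetraenoate (not isolated) | CC(C)=CCC/C(C)=C/CC/C(C)=C/CC/C(COC(C)=O)=C\C(=O)O[Si](C)(C)C | intermediate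
10 | (2E,6E,10E)-3-(acetoxymethyl)-7,11,15-trimethylhexadeca-2,6,10,14-tetraenoic acid | CC(C)=CCC/C(C)=C/CC/C(C)=C/CC/C(COC(C)=O)=C\C(=O)O | intermediate
11 | 16-acetoxy-15-carboxy-ent-labd-13E-en-8-yl cation, trans-fused, as its ion pair with the catalyst anion (not isolated) | CC(=O)OC/C(=C/C(=O)O)CC[C@@H]1[C+](C)CC[C@@H]2C(C)(C)CCC[C@@]12C | intermediate
12 | (5R,9R,10R)-16-acetoxy-ent-labda-7,13E-dien-15-oic acid (H-5 trans to the C-10 methyl, C-9 chain cis to it) | CC(=O)OC/C(=C/C(=O)O)CC[C@@H]1C(C)=CC[C@@H]2C(C)(C)CCC[C@@]12C | intermediate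
13 | (5R,9R,10S)-16-acetoxy-6-oxo-ent-labda-7,13E-dien-15-oic acid | CC(=O)OC/C(=C/C(=O)O)CC[C@@H]1C(C)=CC(=O)[C@@H]2C(C)(C)CCC[C@@]12C | intermediate
14 | (5R,9S,10S)-16-acetoxy-6,17-dioxo-ent-labda-7,13E-dien-15-oic acid | CC(=O)OC/C(=C/C(=O)O)CC[C@@H]1C(C=O)=CC(=O)[C@@H]2C(C)(C)CCC[C@@]12C | intermediate
15 | (5R,9S,10S)-16-acetoxy-6-oxo-ent-labda-7,13E-diene-15,17-dioic acid | CC(=O)OC/C(=C/C(=O)O)CC[C@@H]1C(C(=O)O)=CC(=O)[C@@H]2C(C)(C)CCC[C@@]12C | intermediate
16 | (5R,9S,10S)-16-acetoxy-6-(tosylhydrazono)-ent-labda-7,13E-diene-15,17-dioic acid (6E, NHTs on the C7 side) | CC(=O)OC/C(=C/C(=O)O)CC[C@@H]1C(C(=O)O)=C/C(=N\NS(=O)(=O)c3ccc(C)cc3)[C@@H]2C(C)(C)CCC[C@@]12C | intermediate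
17 | (5R,6S,9S,10S)-16-acetoxy-6-(2-tosylhydrazinyl)-ent-labda-7,13E-diene-15,17-dioic acid, nitrogen on the C-20 methyl face, present as its boryl derivatives (not isolated) | CC(=O)OC/C(=C/C(=O)O)CC[C@@H]1C(C(=O)O)=C[C@H](NNS(=O)(=O)c3ccc(C)cc3)[C@@H]2C(C)(C)CCC[C@@]12C | intermediate
18 | (5R,6S,9S,10S)-16-acetoxy-6-diazenyl-ent-labda-7,13E-diene-15,17-dioic acid (not isolated) | CC(=O)OC/C(=C/C(=O)O)CC[C@@H]1C(C(=O)O)=C[C@H](N=N)[C@@H]2C(C)(C)CCC[C@@]12C | intermediate
19 | (5R,8S,9R,10S)-16-acetoxy-ent-labda-6,13E-diene-15,17-dioic acid = (1R,2S,4aR,8aS)-1-[(3E)-3-(acetoxymethyl)-4-carboxybut-3-en-1-yl]-5,5,8a-trimethyl-1,2,4a,5,6,7,8,8a-octahydronaphthalene-2-carboxylic acid | CC(=O)OC/C(=C/C(=O)O)CC[C@@H]1[C@@H](C(=O)O)C=C[C@@H]2C(C)(C)CCC[C@@]12C | target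

**Totals**
Total steps: 10. Longest linear sequence: 10 (from 1 and 2 to 19).

**Steps most likely to fail, with fallbacks**

Step 5 (the proposed new cyclization) may give low enantioselectivity, the wrong alkene position or incomplete cascade. The fallback uses known chemistry and sets out from 10. Low-temperature superacid bicyclization (FSO3H, 2-nitropropane, −78 °C) gives the trans-fused 7-ene as a racemate, that is 12 together with its mirror image F1. The racemate is resolved by fractional crystallization of the 1-phenylethylammonium salt F2 (made with the amine enantiomer that crystallizes with 12) from ethyl acetate/hexane (chiral-phase chromatography if the salt does not discriminate). Cold 1 M HCl then liberates the acid, and the route is rejoined at 12.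

Step 7 (selenium dioxide on the enone methyl) may be sluggish or over-oxidize. The fallback reverses the order of the C–H oxygenations and sets out from 12. Selenium dioxide in dioxane at reflux oxidizes the vinylic C17 methyl of the isolated 7,8-alkene in the ordinary ene/[2,3] mode to the 17-oxo-7-ene acid F3. Chlorite oxidation gives the 7-ene-15,17-diacid F4. Chromium trioxide–3,5-dimethylpyrazole then oxidizes C6, and the route is rejoined at 15.

Step 10 (reduction of the hindered, conjugated hydrazone in the presence of two CO2H groups) may stall or give conjugate reduction. The fallback replaces the diazene by hydroxyl-directed hydrogenation and sets out from 15. NaBH4/CeCl3·7H2O in MeOH at −20 °C gives the 6-hydroxy-7-ene diacid F5, with hydride entering opposite the C20 methyl. Hydrogenation with [Ir(cod)(PCy3)(py)]PF6 and H2 in CH2Cl2 adds hydrogen to C7=C8 from the hydroxyl face, giving the saturated 6-hydroxy diacid F6 with the same C8 configuration as the target. Brief treatment with N,O-bis(trimethylsilyl)acetamide gives the bis(trimethylsilyl) ester F7. Burgess reagent in benzene at 50 °C then eliminates syn toward C7 only, since H-5 is anti to the hydroxyl, and aqueous work-up rejoins the route at 19.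

**Further compounds**
F1 | step 5 | mirror image of 12, (5S,9S,10S)-16-acetoxylabda-7,13E-dien-15-oic acid, the second component of the racemate | CC(=O)OC/C(=C/C(=O)O)CC[C@H]1C(C)=CC[C@H]2C(C)(C)CCC[C@]12C
F2 | step 5 | 1-phenylethylammonium salt of 12 (one amine enantiomer, whose configuration the SMILES omits) | CC(=O)OC/C(=C/C(=O)[O-])CC[C@@H]1C(C)=CC[C@@H]2C(C)(C)CCC[C@@]12C.CC([NH3+])c1ccccc1
F3 | step 7 | (5R,9S,10R)-16-acetoxy-17-oxo-ent-labda-7,13E-dien-15-oic acid | CC(=O)OC/C(=C/C(=O)O)CC[C@@H]1C(C=O)=CC[C@@H]2C(C)(C)CCC[C@@]12C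
F4 | step 7 | (5R,9S,10R)-16-acetoxy-ent-labda-7,13E-diene-15,17-dioic acid | CC(=O)OC/C(=C/C(=O)O)CC[C@@H]1C(C(=O)O)=CC[C@@H]2C(C)(C)CCC[C@@]12C
F5 | step 10 | (5R,6S,9S,10S)-16-acetoxy-6-hydroxy-ent-labda-7,13E-diene-15,17-dioic acid (OH on the C-20 methyl face) | CC(=O)OC/C(=C/C(=O)O)CC[C@@H]1C(C(=O)O)=C[C@H](O)[C@@H]2C(C)(C)CCC[C@@]12C
F6 | step 10 | (5R,6S,8S,9R,10S)-16-acetoxy-6-hydroxy-ent-labd-13E-ene-15,17-dioic acid | CC(=O)OC/C(=C/C(=O)O)CC[C@@H]1[C@@H](C(=O)O)C[C@H](O)[C@@H]2C(C)(C)CCC[C@@]12C
F7 | step 10 | bis(trimethylsilyl) ester of F6 | CC(=O)OC/C(=C/C(=O)O[Si](C)(C)C)CC[C@@H]1[C@@H](C(=O)O[Si](C)(C)C)C[C@H](O)[C@@H]2C(C)(C)CCC[C@@]12C
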